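**Strategy.** Everything rests on cutting the C3–C4 bond of the cyclohexenone ring (C1 ketone, C2 vinyl CH, C3 methyl-bearing carbon, C4 acetoxy carbinol, C5 and C6 oxirane carbons, C6 carrying the chain). Both ends of that bond are natural electrophiles, C3 as the conjugate position of the C1 enone and C4 as an oxygen-bearing carbon next to the C5–C6 oxirane of the 7-oxabicyclo[4.1.0]heptenone core, so C3 is made the nucleophile: CrCl2 with catalytic NiCl2 converts a (Z)-β-iodoenone into an alkenylchromium that attacks a C4 aldehyde, which closes the carbocycle onto the finished oxirane and creates the C4 stereocentre. The precursor is an acyclic cis-oxirane keto aldehyde carrying the 12-silyloxyfarnesyl chain, its oxirane set by Sharpless epoxidation.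

Key step: step 16

Remark: "TBSO-farnesyl" stands for the (2E,6E,10E)-12-[(tert-butyldimethylsilyl)oxy]-3,7,11-trimethyldodeca-2,6,10-trien-1-yl group and PMB for 4-methoxybenzyl; ring positions C1–C6 are used as defined above.

Assumption: alkoxides and stabilised carbanions that exist only until aqueous work-up are counted as the compound they derive from and get no number; the alkenylchromium of step 16, a separate organometallic species, is numbered.

**Step 1**
Reactants: 1 (2E,6E)-farnesol
Product: 2 (2E,6E)-farnesyl acetate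
Conditions: Ac2O, pyridine, DMAP (cat.), CH2Cl2, 0 °C → rt
Reagents that add atoms: acetic anhydride, CC(=O)OC(C)=O
Why: DMAP-catalysed acylation (esterification) of the primary allylic alcohol is routine and masks the C1 hydroxyl so that the next step can single out the far end of the chain.

**Step 2**
Reactants: 2 (2E,6E)-farnesyl acetate
Product: 3 (2E,6E,10E)-12-hydroxy-3,7,11-trimethyldodeca-2,6,10-trien-1-yl acetate
Conditions: SeO2 (cat.), salicylic acid (cat.), t-BuOOH (70% aq.), CH2Cl2, rt
Reagents that add atoms: tert-butyl hydroperoxide, CC(C)(C)OO (the oxygen atom, relayed through catalytic SeO2)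
Why: Catalytic SeO2/t-BuOOH allylic oxidation (Riley oxidation: ene reaction, then [2,3]-sigmatropic shift) attacks the terminal, most electron-rich trisubstituted alkene of farnesyl esters at its E-methyl group, the alkene next to the acetate being deactivated, so the 12-alcohol should form with the 10E geometry kept.

**Step 3**
Reactants: 3 (2E,6E,10E)-12-hydroxyfarnesyl acetate
Product: 4 (2E,6E,10E)-12-[(tert-butyldimethylsilyl)oxy]-3,7,11-trimethyldodeca-2,6,10-trien-1-yl acetate
Conditions: TBSCl, imidazole, DMF, rt
Reagents that add atoms: tert-butyldimethylsilyl chloride, CC(C)(C)[Si](C)(C)Cl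
Why: Imidazole-promoted silylation of a primary alcohol is reliable, and the silyl ether must be in place before the hydroxyl-directed epoxidation so that the chain alkenes have no free allylic hydroxyl.

**Step 4**
Reactants: 4 silyloxyfarnesyl acetate
Product: 5 (2E,6E,10E)-12-[(tert-butyldimethylsilyl)oxy]-3,7,11-trimethyldodeca-2,6,10-trien-1-ol
Conditions: K2CO3, MeOH, rt
Reagents that add atoms: none
Why: Base-catalysed transesterification in methanol removes the acetate, while the silyl ether is stable to K2CO3/MeOH.

**Step 5**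
Reactants: 5 12-silyloxyfarnesol
Product: 6 (2E,6E,10E)-1-bromo-12-[(tert-butyldimethylsilyl)oxy]-3,7,11-trimethyldodeca-2,6,10-triene (TBSO-farnesyl bromide; used without chromatography)
Conditions: CBr4, PPh3, CH2Cl2, −20 → 0 °C
Reagents that add atoms: carbon tetrabromide, BrC(Br)(Br)Br
Why: The Appel reaction converts the primary allylic alcohol into the bromide by SN2 displacement of an alkoxyphosphonium ion under neutral conditions, which at low temperature should avoid allylic transposition, E/Z scrambling and loss of the silyl ether.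

**Step 6**
Reactants: 7 methyl 2-[bis(2,2,2-trifluoroethoxy)phosphoryl]acetate (twofold excess); 6 TBSO-farnesyl bromide
Product: 8 methyl 2-[bis(2,2,2-trifluoroethoxy)phosphoryl]-2-(TBSO-farnesyl)acetate (racemic)
Conditions: NaH, THF, 0 °C; then 6, 0 °C → rt
Reagents that add atoms: none
Why: The sodium salt of the phosphonoacetate is a stabilised carbanion that is C-alkylated by the primary allylic bromide in an SN2 reaction, the excess of 7 keeping dialkylation down; the new stereocentre is racemic and is destroyed in step 7.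

**Step 7**
Reactants: 8 α-(TBSO-farnesyl) phosphonoacetate; 9 2-[(4-methoxybenzyl)oxy]acetaldehyde
Product: 10 methyl (2Z)-2-(TBSO-farnesyl)-4-[(4-methoxybenzyl)oxy]but-2-enoate
Conditions: KN(SiMe3)2, 18-crown-6, THF, −78 °C; then 9
Reagents that add atoms: none
Why: In the Still–Gennari olefination the electron-poor bis(trifluoroethyl) phosphonate eliminates from the kinetic adduct under dissociating conditions, so the ester and the CH2OPMB group should end up cis (2Z), the geometry that later puts C1 and C4 on the same side of the oxirane.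

**Step 8**
Reactants: 10 (2Z)-ester
Product: 11 (2Z)-2-(TBSO-farnesyl)-4-[(4-methoxybenzyl)oxy]but-2-en-1-ol
Conditions: iBu2AlH, CH2Cl2, −78 → 0 °C
Reagents that add atoms: none
Why: iBu2AlH reduces the conjugated ester to the allylic alcohol by 1,2-hydride delivery without touching the alkenes, the silyl ether or the PMB ether.

**Step 9**
Reactants: 11 (2Z)-allylic alcohol
Product: 12 [(2S,3R)-2-(TBSO-farnesyl)-3-{[(4-methoxybenzyl)oxy]methyl}oxiran-2-yl]methanol
Conditions: Ti(OiPr)4 (cat.), L-(+)-diethyl tartrate (cat.), t-BuOOH (anhydrous, in decane), 4 Å molecular sieves, CH2Cl2, −20 °C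
Reagents that add atoms: tert-butyl hydroperoxide, CC(C)(C)OO
Why: The Sharpless asymmetric epoxidation transfers oxygen only to the alkene whose allylic hydroxyl is bound to titanium, so the three chain alkenes are left alone, and L-(+)-diethyl tartrate delivers oxygen in the same facial sense that takes E allylic alcohols to 2S,3S epoxy alcohols, which for this Z, 2-substituted substrate means the 2S,3R oxirane and hence C5 and C6 of the target.

**Step 10**
Reactants: 12 epoxy alcohol
Product: 13 (2R,3R)-2-(TBSO-farnesyl)-3-{[(4-methoxybenzyl)oxy]methyl}oxirane-2-carbaldehyde (same spatial arrangement as 12; the C2 descriptor changes only through the priority rules)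
Conditions: Dess–Martin periodinane, pyridine, CH2Cl2, 0 °C → rt
Reagents that add atoms: none
Why: Dess–Martin oxidation under pyridine buffering takes the primary epoxy alcohol to the aldehyde without opening the oxirane, and the α-carbon is quaternary so nothing can epimerise.

**Step 11**
Reactants: 13 epoxy aldehyde; 14 1-propynylmagnesium bromide
Product: 15 1-[(2S,3R)-2-(TBSO-farnesyl)-3-{[(4-methoxybenzyl)oxy]methyl}oxiran-2-yl]but-2-yn-1-ol (both carbinol epimers)
Conditions: THF, −78 → −40 °C; aq. NH4Cl
Reagents that add atoms: none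
Why: Grignard 1,2-addition of the alkynyl nucleophile to the aldehyde is fast at low temperature and does not open the oxirane; the new carbinol centre forms as a mixture and is removed by the next oxidation.

**Step 12**
Reactants: 15 propargylic alcohol
Product: 16 1-[(2R,3R)-2-(TBSO-farnesyl)-3-{[(4-methoxybenzyl)oxy]methyl}oxiran-2-yl]but-2-yn-1-one
Conditions: Dess–Martin periodinane, pyridine, CH2Cl2, 0 °C → rt
Reagents that add atoms: none
Why: Dess–Martin oxidation of the secondary propargylic alcohol gives the ynone under near-neutral conditions that leave the oxirane and both ethers intact.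

**Step 13**
Reactants: 16 epoxy ynone
Product: 17 (2Z)-3-iodo-1-[(2R,3R)-2-(TBSO-farnesyl)-3-{[(4-methoxybenzyl)oxy]methyl}oxiran-2-yl]but-2-en-1-one
Conditions: LiI (1.2 equiv), AcOH (1.5 equiv), MeCN, 0 °C → rt, dark
Reagents that add atoms: lithium iodide, [Li+].[I-]
Why: Iodide adds to the ynone in a conjugate (Michael) fashion and the allenolate is protonated anti to iodine, so this hydroiodination should give the kinetic Z isomer with iodine cis to the carbonyl, while the oxirane, electron-poor and quaternary at the carbon α to the ketone, should be opened far more slowly than the ynone is consumed.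

**Step 14**
Reactants: 17 (Z)-β-iodoenone PMB ether
Product: 18 (2Z)-1-[(2R,3R)-3-(hydroxymethyl)-2-(TBSO-farnesyl)oxiran-2-yl]-3-iodobut-2-en-1-one
Conditions: DDQ, CH2Cl2/H2O (buffered at pH 7), 0 °C
Reagents that add atoms: none
Why: DDQ cleaves the PMB ether by oxidation at the electron-rich benzylic position followed by hydrolysis, conditions under which the silyl ether, the oxirane, the iodoenone and the isolated alkenes are inert.

**Step 15**
Reactants: 18 primary alcohol
Product: 19 (2S,3R)-3-[(2Z)-3-iodobut-2-enoyl]-3-(TBSO-farnesyl)oxirane-2-carbaldehyde (the cyclisation precursor; used at once)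
Conditions: Dess–Martin periodinane, pyridine, CH2Cl2, 0 °C
Reagents that add atoms: none
Why: Dess–Martin oxidation converts the primary alcohol (the open form, in equilibrium with any cyclic hemiketal onto C1) into the aldehyde, whose only α-hydrogen sits on the oxirane and is not enolisable under these conditions.

**Step 16**
Reactants: 19 (Z)-β-iodoenone epoxy aldehyde
Product: 21 (1R,5R,6R)-5-hydroxy-4-methyl-1-(TBSO-farnesyl)-7-oxabicyclo[4.1.0]hept-3-en-2-one, via alkenylchromium dichloride 20 (not isolated)
Conditions: CrCl2 (4 equiv), NiCl2 (0.02 equiv), degassed DMSO/THF, rt, 0.005 M; aq. NH4Cl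
Reagents that add atoms: none
Why: Zerovalent nickel, generated from NiCl2 by CrCl2, inserts into the activated C3–I bond and hands the alkenyl group with retention of geometry to trivalent chromium, and the resulting β-acyl alkenylchromium 20 adds to the C4 aldehyde. The closest known reaction type is the intramolecular Nozaki–Hiyama–Kishi addition of alkenyl iodides to aldehydes, in which β-iodo enones and enoates are established partners. The six-membered carbocycle closes in the 6-exo-trig mode (aldehyde oxygen outside the new ring), helped by the Z alkene and the cis-disubstituted oxirane, which hold C3 and C4 side by side. The one new stereocentre, C4, is set under substrate control: trivalent chromium bound to both the aldehyde oxygen and the oxirane oxygen holds the carbonyl oxygen syn to the oxirane, which also keeps the bulky chromium alkoxide on the face away from the C6 chain, so the hydroxyl should emerge cis to the oxirane (4R). The step needs chemoselectivity for the C–I bond over the epoxy ketone and the aldehyde, which fast nickel insertion into an electron-poor alkenyl iodide at room temperature, a small excess of CrCl2 and the non-basic organochromium should provide, and it needs high dilution to outrun intermolecular addition. C5 and C6 are untouched, and because C6 is quaternary the precursor can neither enolise towards the oxirane nor aromatise.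

**Step 17**
Reactants: 21 cyclised alcohol
Product: 22 (1R,2R,6R)-3-methyl-5-oxo-6-(TBSO-farnesyl)-7-oxabicyclo[4.1.0]hept-3-en-2-yl acetate
Conditions: Ac2O, pyridine, DMAP (cat.), CH2Cl2, 0 °C
Reagents that add atoms: acetic anhydride, CC(=O)OC(C)=O
Why: DMAP-catalysed acylation esterifies the secondary allylic alcohol with retention at C4 under mild conditions that the epoxy enone tolerates.

**Step 18**
Reactants: 22 silyl-protected acetate
Product: 23 yanuthone L
Conditions: HF·pyridine, pyridine, THF, 0 °C → rt
Reagents that add atoms: none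
Why: Buffered HF·pyridine cleaves the primary allylic silyl ether through formation of the strong Si–F bond under mildly acidic conditions, avoiding basic fluoride sources that could cleave the acetate or trigger elimination at the γ-acetoxy enone.

**Compound list**

1 | (2E,6E)-farnesol | OC/C=C(\C)CC/C=C(\C)CCC=C(C)C | starting material
2 | (2E,6E)-farnesyl acetate | CC(=O)OC/C=C(\C)CC/C=C(\C)CCC=C(C)C | intermediate
3 | (2E,6E,10E)-12-hydroxy-3,7,11-trimethyldodeca-2,6,10-trien-1-yl acetate | CC(=O)OC/C=C(\C)CC/C=C(\C)CC/C=C(\C)CO | intermediate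
4 | (2E,6E,10E)-12-[(tert-butyldimethylsilyl)oxy]-3,7,11-trimethyldodeca-2,6,10-trien-1-yl acetate | CC(=O)OC/C=C(\C)CC/C=C(\C)CC/C=C(\C)CO[Si](C)(C)C(C)(C)C | intermediate
5 | (2E,6E,10E)-12-[(tert-butyldimethylsilyl)oxy]-3,7,11-trimethyldodeca-2,6,10-trien-1-ol | OC/C=C(\C)CC/C=C(\C)CC/C=C(\C)CO[Si](C)(C)C(C)(C)C | intermediate
6 | (2E,6E,10E)-1-bromo-12-[(tert-butyldimethylsilyl)oxy]-3,7,11-trimethyldodeca-2,6,10-triene | BrC/C=C(\C)CC/C=C(\C)CC/C=C(\C)CO[Si](C)(C)C(C)(C)C | intermediate
7 | methyl 2-[bis(2,2,2-trifluoroethoxy)phosphoryl]acetate | COC(=O)CP(=O)(OCC(F)(F)F)OCC(F)(F)F | starting material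
8 | methyl 2-[bis(2,2,2-trifluoroethoxy)phosphoryl]-2-(TBSO-farnesyl)acetate (racemic) | COC(=O)C(C/C=C(\C)CC/C=C(\C)CC/C=C(\C)CO[Si](C)(C)C(C)(C)C)P(=O)(OCC(F)(F)F)OCC(F)(F)F | intermediate
9 | 2-[(4-methoxybenzyl)oxy]acetaldehyde | COc1ccc(COCC=O)cc1 | starting material
10 | methyl (2Z)-2-(TBSO-farnesyl)-4-[(4-methoxybenzyl)oxy]but-2-enoate | COC(=O)/C(C/C=C(\C)CC/C=C(\C)CC/C=C(\C)CO[Si](C)(C)C(C)(C)C)=C\COCc1ccc(OC)cc1 | intermediate
11 | (2Z)-2-(TBSO-farnesyl)-4-[(4-methoxybenzyl)oxy]but-2-en-1-ol | OC/C(C/C=C(\C)CC/C=C(\C)CC/C=C(\C)CO[Si](C)(C)C(C)(C)C)=C\COCc1ccc(OC)cc1 | intermediate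
12 | [(2S,3R)-2-(TBSO-farnesyl)-3-{[(4-methoxybenzyl)oxy]methyl}oxiran-2-yl]methanol | OC[C@]1(C/C=C(\C)CC/C=C(\C)CC/C=C(\C)CO[Si](C)(C)C(C)(C)C)O[C@@H]1COCc2ccc(OC)cc2 | intermediate
13 | (2R,3R)-2-(TBSO-farnesyl)-3-{[(4-methoxybenzyl)oxy]methyl}oxirane-2-carbaldehyde | O=C[C@]1(C/C=C(\C)CC/C=C(\C)CC/C=C(\C)CO[Si](C)(C)C(C)(C)C)O[C@@H]1COCc2ccc(OC)cc2 | intermediate
14 | 1-propynylmagnesium bromide | CC#C[Mg]Br | starting material
15 | 1-[(2S,3R)-2-(TBSO-farnesyl)-3-{[(4-methoxybenzyl)oxy]methyl}oxiran-2-yl]but-2-yn-1-ol (both carbinol epimers) | CC#CC(O)[C@]1(C/C=C(\C)CC/C=C(\C)CC/C=C(\C)CO[Si](C)(C)C(C)(C)C)O[C@@H]1COCc2ccc(OC)cc2 | intermediate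
16 | 1-[(2R,3R)-2-(TBSO-farnesyl)-3-{[(4-methoxybenzyl)oxy]methyl}oxiran-2-yl]but-2-yn-1-one | CC#CC(=O)[C@]1(C/C=C(\C)CC/C=C(\C)CC/C=C(\C)CO[Si](C)(C)C(C)(C)C)O[C@@H]1COCc2ccc(OC)cc2 | intermediate
17 | (2Z)-3-iodo-1-[(2R,3R)-2-(TBSO-farnesyl)-3-{[(4-methoxybenzyl)oxy]methyl}oxiran-2-yl]but-2-en-1-one | C/C(I)=C/C(=O)[C@]1(C/C=C(\C)CC/C=C(\C)CC/C=C(\C)CO[Si](C)(C)C(C)(C)C)O[C@@H]1COCc2ccc(OC)cc2 | intermediate
18 | (2Z)-1-[(2R,3R)-3-(hydroxymethyl)-2-(TBSO-farnesyl)oxiran-2-yl]-3-iodobut-2-en-1-one | C/C(I)=C/C(=O)[C@]1(C/C=C(\C)CC/C=C(\C)CC/C=C(\C)CO[Si](C)(C)C(C)(C)C)O[C@@H]1CO | intermediate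
19 | (2S,3R)-3-[(2Z)-3-iodobut-2-enoyl]-3-(TBSO-farnesyl)oxirane-2-carbaldehyde | C/C(I)=C/C(=O)[C@]1(C/C=C(\C)CC/C=C(\C)CC/C=C(\C)CO[Si](C)(C)C(C)(C)C)O[C@@H]1C=O | intermediate
20 | alkenylchromium dichloride derived from 19 (iodine replaced by CrCl2, Z geometry kept, solvent ligands omitted) | C/C([Cr](Cl)Cl)=C/C(=O)[C@]1(C/C=C(\C)CC/C=C(\C)CC/C=C(\C)CO[Si](C)(C)C(C)(C)C)O[C@@H]1C=O | intermediate
21 | (1R,5R,6R)-5-hydroxy-4-methyl-1-(TBSO-farnesyl)-7-oxabicyclo[4.1.0]hept-3-en-2-one | O[C@@H]1C(C)=CC(=O)[C@]2(C/C=C(\C)CC/C=C(\C)CC/C=C(\C)CO[Si](C)(C)C(C)(C)C)O[C@H]12 | intermediate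
22 | (1R,2R,6R)-3-methyl-5-oxo-6-(TBSO-farnesyl)-7-oxabicyclo[4.1.0]hept-3-en-2-yl acetate | CC(=O)O[C@@H]1C(C)=CC(=O)[C@]2(C/C=C(\C)CC/C=C(\C)CC/C=C(\C)CO[Si](C)(C)C(C)(C)C)O[C@H]12 | intermediate
23 | yanuthone L, (1R,2R,6R)-6-[(2E,6E,10E)-12-hydroxy-3,7,11-trimethyldodeca-2,6,10-trien-1-yl]-3-methyl-5-oxo-7-oxabicyclo[4.1.0]hept-3-en-2-yl acetate | CC(=O)O[C@@H]1C(C)=CC(=O)[C@]2(C/C=C(\C)CC/C=C(\C)CC/C=C(\C)CO)O[C@H]12 | target

**Totals.** Total step count: 18. Longest linear sequence: 18 steps (1 to 23); 7, 9 and 14 are bought and used directly.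

**Steps most likely to fail**

1. Step 16. The aldehyde may react through the dipole-minimised rotamer instead of the chelated one, so that facial selectivity at C4 is poor or reversed while the ring still closes. The fallback sets out from 19 and returns at 22. The closure is run as in step 16 and the C4 epimer, (1R,5S,6R)-5-hydroxy-4-methyl-1-(TBSO-farnesyl)-7-oxabicyclo[4.1.0]hept-3-en-2-one F1, is separated from any 21. F1 is then esterified with inversion under Mitsunobu conditions (PPh3, diisopropyl azodicarboxylate, AcOH, THF, 0 °C): acetate displaces the oxyphosphonium group at C4 in an SN2 reaction, which gives 22 directly. The SN2′ path would have to attack C2, the carbon α to the ketone, and is disfavoured. Any 21 formed alongside goes through step 17 as planned, so both epimers converge on 22 and the C4 configuration is then fixed by substitution instead of by the addition.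

2. Step 13. Iodide under acid may open the oxirane (iodohydrin formation, then reductive loss of iodine), or the Z iodoalkene may equilibrate by iodide addition–elimination. The fallback sets out from 13 and returns at 17; it brings iodine in under neutral conditions through tin. Propyne and Me3SnSnMe3 with catalytic Pd(PPh3)4 give, by syn distannylation, (Z)-1,2-bis(trimethylstannyl)prop-1-ene F2. MeLi (THF, −78 °C) exchanges only the terminal, less hindered tin, and the alkenyllithium adds to aldehyde 13 to give (2Z)-1-[(2S,3R)-2-(TBSO-farnesyl)-3-{[(4-methoxybenzyl)oxy]methyl}oxiran-2-yl]-3-(trimethylstannyl)but-2-en-1-ol F3 as a mixture of carbinol epimers. Iododestannylation (I2, CH2Cl2, 0 °C) is stereoretentive and much faster than any reaction of iodine with the chain alkenes; it gives (2Z)-3-iodo-1-[(2S,3R)-2-(TBSO-farnesyl)-3-{[(4-methoxybenzyl)oxy]methyl}oxiran-2-yl]but-2-en-1-ol F4. Dess–Martin oxidation (pyridine, CH2Cl2) of F4 then gives 17.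

3. Step 9. Oxygen transfer may be slow and enantioselectivity eroded, the usual weakness of Z-configured allylic alcohols in the titanium–tartrate system. The fallback goes from 11 to 12 by vanadium-catalysed asymmetric epoxidation with a chiral C2-symmetric bishydroxamic acid ligand (VO(OiPr)3, ligand, aqueous t-BuOOH, CH2Cl2, 0 °C). This is a different catalyst class with its own stereochemical model, and it performs best with Z and 2-substituted allylic alcohols. It is also hydroxyl-directed, so the chain alkenes stay untouched. The ligand antipode would be chosen to give the 2S,3R oxirane and the sense checked against material from the titanium system (Mosher ester analysis). This fallback makes no new compound (none F0).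

**Further compounds**

F1 | step 16 | (1R,5S,6R)-5-hydroxy-4-methyl-1-(TBSO-farnesyl)-7-oxabicyclo[4.1.0]hept-3-en-2-one | O[C@H]1C(C)=CC(=O)[C@]2(C/C=C(\C)CC/C=C(\C)CC/C=C(\C)CO[Si](C)(C)C(C)(C)C)O[C@H]12
F2 | step 13 | (Z)-1,2-bis(trimethylstannyl)prop-1-ene | C/C(=C/[Sn](C)(C)C)[Sn](C)(C)C
F3 | step 13 | (2Z)-1-[(2S,3R)-2-(TBSO-farnesyl)-3-{[(4-methoxybenzyl)oxy]methyl}oxiran-2-yl]-3-(trimethylstannyl)but-2-en-1-ol | C/C([Sn](C)(C)C)=C/C(O)[C@]1(C/C=C(\C)CC/C=C(\C)CC/C=C(\C)CO[Si](C)(C)C(C)(C)C)O[C@@H]1COCc2ccc(OC)cc2
F4 | step 13 | (2Z)-3-iodo-1-[(2S,3R)-2-(TBSO-farnesyl)-3-{[(4-methoxybenzyl)oxy]methyl}oxiran-2-yl]but-2-en-1-ol | C/C(I)=C/C(O)[C@]1(C/C=C(\C)CC/C=C(\C)CC/C=C(\C)CO[Si](C)(C)C(C)(C)C)O[C@@H]1COCc2ccc(OC)cc2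
F0 | step 9 | none | none
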